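**Retrosynthetic overview**
- Pestalone H ⇐ global MOM removal ⇐ DIBAL-H opening of a 2,2-dimethyl-1,3-benzodioxin-4-one, which unmasks the CHO and the adjacent phenol of ring B in one operation.
- Ring B (built de novo, last) ⇐ aromatising intramolecular aldol condensation of a triketo-dioxinone that already carries the prenyl group and the ring-A aroyl group.
- Key C–C bond (C1'–C6' of ring B) ⇐ intermolecular aldol addition of the dianion of a prenylated keto-dioxinone to the ring-A arylglyoxal, then oxidation.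
- Keto-dioxinone ⇐ 2,2,6-trimethyl-1,3-dioxin-4-one + acetyl chloride + prenyl bromide; arylglyoxal ⇐ ring-A benzaldehyde (vinyl addition, oxidation, ozonolysis).
- Ring A is present from the start (3-methoxy-5-methylphenol); Br, Cl and CHO are installed by substituent-directed aromatic substitution, so only ring B is formed in the route.

Assumption: Pestalone H has no stereogenic element, so no enantiocontrol is needed; the transient stereocentres in 10 and 22 are carried as racemate/diastereomer mixtures and are destroyed later.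

Abbreviation: ArA = 3-bromo-5-chloro-2-methoxy-6-(methoxymethoxy)-4-methylphenyl.

**Route**

Step 1
Reactants: 1 3-methoxy-5-methylphenol
Product: 2 triisopropyl(3-methoxy-5-methylphenoxy)silane
Conditions: TIPSCl, imidazole, DMF, rt
Reagents that add atoms: triisopropylsilyl chloride, CC(C)[Si](Cl)(C(C)C)C(C)C
Why: Standard O-silylation; the bulky silyl ether is installed to steer the following bromination away from its own ortho positions.

Step 2
Reactants: 2 triisopropyl(3-methoxy-5-methylphenoxy)silane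
Product: 3 (4-bromo-3-methoxy-5-methylphenoxy)triisopropylsilane
Conditions: NBS (1.0 equiv), MeCN, 0 °C to rt
Reagents that add atoms: N-bromosuccinimide, O=C1CCC(=O)N1Br
Why: Electrophilic aromatic bromination goes para to the silyloxy group and ortho to OMe, because the other activated site is shielded by TIPS and the position between the two oxygens is the least reactive in orcinol ethers.

Step 3
Reactants: 3 (4-bromo-3-methoxy-5-methylphenoxy)triisopropylsilane
Product: 4 4-bromo-3-methoxy-5-methylphenol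
Conditions: TBAF, THF, 0 °C; 1 M HCl work-up
Reagents that add atoms: none
Why: Fluoride-mediated desilylation of an aryl silyl ether is fast and leaves the aryl bromide untouched.

Step 4
Reactants: 4 4-bromo-3-methoxy-5-methylphenol
Product: 5 4-bromo-2-chloro-5-methoxy-3-methylphenol
Conditions: NCS (1.05 equiv), cat. TsOH·H2O, MeCN, rt
Reagents that add atoms: N-chlorosuccinimide, O=C1CCC(=O)N1Cl
Why: Electrophilic aromatic chlorination takes the site ortho to OH and para to OMe (next to the methyl), as is general for orcinol derivatives, leaving only the position between the oxygens free.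

Step 5
Reactants: 5 4-bromo-2-chloro-5-methoxy-3-methylphenol; 6 paraformaldehyde
Product: 7 3-bromo-5-chloro-6-hydroxy-2-methoxy-4-methylbenzaldehyde
Conditions: MgCl2, Et3N, MeCN, reflux; 1 M HCl work-up
Reagents that add atoms: none
Why: Casnati–Skattebøl magnesium-mediated ortho-formylation delivers CHO exclusively ortho to the phenol, and only one ortho position is left (a second formaldehyde acts as hydride acceptor).

Step 6
Reactants: 7 3-bromo-5-chloro-6-hydroxy-2-methoxy-4-methylbenzaldehyde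
Product: 8 3-bromo-5-chloro-2-methoxy-6-(methoxymethoxy)-4-methylbenzaldehyde
Conditions: MOMCl, iPr2NEt, cat. DMAP, CH2Cl2, 0 °C to reflux
Reagents that add atoms: chloromethyl methyl ether, COCCl
Why: MOM etherification masks the phenol through the base, organometallic and oxidation steps and is removed at the end by mild acid.

Step 7
Reactants: 8 3-bromo-5-chloro-2-methoxy-6-(methoxymethoxy)-4-methylbenzaldehyde; 9 vinylmagnesium bromide
Product: 10 rac-1-(ArA)prop-2-en-1-ol
Conditions: THF, −78 to 0 °C; then H2O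
Reagents that add atoms: none
Why: Grignard 1,2-addition to the aldehyde is faster than any halogen–magnesium exchange at low temperature; the new stereocentre is racemic and removed in step 8.

Step 8
Reactants: 10 rac-1-(ArA)prop-2-en-1-ol
Product: 11 1-(ArA)prop-2-en-1-one
Conditions: DMP, CH2Cl2, 0 °C to rt
Reagents that add atoms: none
Why: Dess–Martin oxidation of an allylic/benzylic secondary alcohol is mild and tolerates MOM ether and aryl halides.

Step 9
Reactants: 11 1-(ArA)prop-2-en-1-one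
Product: 13 2-(ArA)-2-oxoacetaldehyde, via secondary ozonide 12 (not isolated)
Conditions: O3, CH2Cl2, −78 °C (Sudan III end point); then Me2S, −78 °C to rt
Reagents that add atoms: ozone, [O-][O+]=O
Why: Ozonolysis with reductive work-up cleaves the vinyl group to give the anhydrous, non-enolisable arylglyoxal; the fully substituted, acyl-deactivated arene reacts much more slowly than the alkene.

Step 10
Reactants: 14 2,2,6-trimethyl-4H-1,3-dioxin-4-one; 15 acetyl chloride
Product: 17 2,2-dimethyl-6-(2-oxopropyl)-4H-1,3-dioxin-4-one, via lithium dienolate 16 (not isolated)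
Conditions: LiHMDS, THF, −78 °C (2 equiv of 14 and base); then AcCl, −78 °C; 1 M HCl work-up
Reagents that add atoms: none
Why: Claisen-type C-acylation of the vinylogous (γ) lithium enolate of the dioxinone, the standard entry to keto-dioxinones.

Step 11
Reactants: 17 2,2-dimethyl-6-(2-oxopropyl)-4H-1,3-dioxin-4-one; 18 prenyl bromide
Product: 20 2,2-dimethyl-6-(6-methyl-2-oxohept-5-en-1-yl)-4H-1,3-dioxin-4-one, via dilithio dianion 19 (not isolated)
Conditions: LDA (2.1 equiv), THF, −78 °C; then 18, −78 to −20 °C; 1 M HCl work-up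
Reagents that add atoms: none
Why: Weiler-type dianion alkylation occurs at the more reactive terminal enolate carbon by SN2, placing the future prenyl group one carbon from the ketone.

Step 12 (key step)
Reactants: 20 2,2-dimethyl-6-(6-methyl-2-oxohept-5-en-1-yl)-4H-1,3-dioxin-4-one; 13 2-(ArA)-2-oxoacetaldehyde
Product: 22 6-{3-[2-(ArA)-1-hydroxy-2-oxoethyl]-6-methyl-2-oxohept-5-en-1-yl}-2,2-dimethyl-4H-1,3-dioxin-4-one (diastereomer mixture), via dilithio dianion 21 (not isolated)
Conditions: LDA (2.2 equiv), THF, −78 °C; then 13 in THF, −78 °C; AcOH quench at −78 °C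
Reagents that add atoms: none
Why: Intermolecular aldol addition of the terminal (α') enolate carbon of the keto-dioxinone dianion to the aldehyde of the glyoxal, whose di-ortho-substituted aryl ketone is shielded; the two new stereocentres form unselectively and are both erased in step 13.

Step 13
Reactants: 22 6-{3-[2-(ArA)-1-hydroxy-2-oxoethyl]-6-methyl-2-oxohept-5-en-1-yl}-2,2-dimethyl-4H-1,3-dioxin-4-one
Product: 24 5-(ArA-carbonyl)-7-hydroxy-2,2-dimethyl-6-(3-methylbut-2-en-1-yl)-4H-1,3-benzodioxin-4-one, via triketo-dioxinone 23 (not isolated)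
Conditions: DMP, CH2Cl2, 0 °C to rt; filter and concentrate; then Et3N, CH2Cl2, rt
Reagents that add atoms: none
Why: Dess–Martin oxidation gives the tricarbonyl chain, and base-promoted intramolecular aldol condensation of dioxinone C5 onto the activated α-diketone carbonyl, followed by dehydration and enolisation, aromatises to ring B (biomimetic resorcylate formation) with aroyl, prenyl and OH in their final positions.

Step 14
Reactants: 24 5-(ArA-carbonyl)-7-hydroxy-2,2-dimethyl-6-(3-methylbut-2-en-1-yl)-4H-1,3-benzodioxin-4-one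
Product: 25 5-(ArA-carbonyl)-7-(methoxymethoxy)-2,2-dimethyl-6-(3-methylbut-2-en-1-yl)-4H-1,3-benzodioxin-4-one
Conditions: MOMCl, iPr2NEt, CH2Cl2, 0 °C to rt
Reagents that add atoms: chloromethyl methyl ether, COCCl
Why: MOM etherification of the free phenol prevents an aluminium phenoxide from deactivating the para lactone carbonyl in the next reduction.

Step 15
Reactants: 25 5-(ArA-carbonyl)-7-(methoxymethoxy)-2,2-dimethyl-6-(3-methylbut-2-en-1-yl)-4H-1,3-benzodioxin-4-one
Product: 26 2-(ArA-carbonyl)-6-hydroxy-4-(methoxymethoxy)-3-(3-methylbut-2-en-1-yl)benzaldehyde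
Conditions: DIBAL-H (1.5 equiv), CH2Cl2, −78 °C; MeOH then aq. Rochelle salt
Reagents that add atoms: none
Why: Partial hydride reduction of the acetonide-type lactone gives an aluminium hemiacetal that is stable at −78 °C and collapses on work-up to the salicylaldehyde and acetone, while the tetra-ortho-substituted diaryl ketone is sterically protected.

Step 16
Reactants: 26 2-(ArA-carbonyl)-6-hydroxy-4-(methoxymethoxy)-3-(3-methylbut-2-en-1-yl)benzaldehyde
Product: 27 Pestalone H
Conditions: 3 M aq. HCl, MeOH/THF, rt to 40 °C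
Reagents that add atoms: none
Why: Acid-catalysed acetal cleavage removes both MOM ethers under non-basic, non-nucleophilic conditions, which avoids the base-induced Cannizzaro–Tishchenko lactonisation of the keto-aldehyde.

**Compound list**
1 | 3-methoxy-5-methylphenol | COc1cc(C)cc(O)c1 | starting material
2 | triisopropyl(3-methoxy-5-methylphenoxy)silane | COc1cc(C)cc(O[Si](C(C)C)(C(C)C)C(C)C)c1 | intermediate
3 | (4-bromo-3-methoxy-5-methylphenoxy)triisopropylsilane | COc1cc(O[Si](C(C)C)(C(C)C)C(C)C)cc(C)c1Br | intermediate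
4 | 4-bromo-3-methoxy-5-methylphenol | COc1cc(O)cc(C)c1Br | intermediate
5 | 4-bromo-2-chloro-5-methoxy-3-methylphenol | COc1cc(O)c(Cl)c(C)c1Br | intermediate
6 | paraformaldehyde (formaldehyde unit) | C=O | starting material
7 | 3-bromo-5-chloro-6-hydroxy-2-methoxy-4-methylbenzaldehyde | COc1c(C=O)c(O)c(Cl)c(C)c1Br | intermediate
8 | 3-bromo-5-chloro-2-methoxy-6-(methoxymethoxy)-4-methylbenzaldehyde | COCOc1c(Cl)c(C)c(Br)c(OC)c1C=O | intermediate
9 | vinylmagnesium bromide | C=C[Mg]Br | starting material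
10 | rac-1-(ArA)prop-2-en-1-ol | C=CC(O)c1c(OC)c(Br)c(C)c(Cl)c1OCOC | intermediate
11 | 1-(ArA)prop-2-en-1-one | C=CC(=O)c1c(OC)c(Br)c(C)c(Cl)c1OCOC | intermediate
12 | 3-(ArA-carbonyl)-1,2,4-trioxolane (secondary ozonide) | O=C(C1OCOO1)c1c(OC)c(Br)c(C)c(Cl)c1OCOC | intermediate
13 | 2-(ArA)-2-oxoacetaldehyde (ring-A arylglyoxal) | O=CC(=O)c1c(OC)c(Br)c(C)c(Cl)c1OCOC | intermediate
14 | 2,2,6-trimethyl-4H-1,3-dioxin-4-one | CC1=CC(=O)OC(C)(C)O1 | starting material
15 | acetyl chloride | CC(=O)Cl | starting material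
16 | lithium dienolate of 14 (lithium 2,2-dimethyl-6-methylidene-6H-1,3-dioxin-4-olate) | C=C1C=C(O[Li])OC(C)(C)O1 | intermediate
17 | 2,2-dimethyl-6-(2-oxopropyl)-4H-1,3-dioxin-4-one | CC(=O)CC1=CC(=O)OC(C)(C)O1 | intermediate
18 | prenyl bromide (1-bromo-3-methylbut-2-ene) | CC(C)=CCBr | starting material
19 | dilithio dianion of 17 | C=C(O[Li])C=C1C=C(O[Li])OC(C)(C)O1 | intermediate
20 | 2,2-dimethyl-6-(6-methyl-2-oxohept-5-en-1-yl)-4H-1,3-dioxin-4-one | CC(C)=CCCC(=O)CC1=CC(=O)OC(C)(C)O1 | intermediate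
21 | dilithio dianion of 20 | CC(C)=CCC=C(O[Li])C=C1C=C(O[Li])OC(C)(C)O1 | intermediate
22 | 6-{3-[2-(ArA)-1-hydroxy-2-oxoethyl]-6-methyl-2-oxohept-5-en-1-yl}-2,2-dimethyl-4H-1,3-dioxin-4-one (diastereomer mixture, racemic) | CC(C)=CCC(C(=O)CC1=CC(=O)OC(C)(C)O1)C(O)C(=O)c1c(OC)c(Br)c(C)c(Cl)c1OCOC | intermediate
23 | 6-{3-[2-(ArA)-2-oxoacetyl]-6-methyl-2-oxohept-5-en-1-yl}-2,2-dimethyl-4H-1,3-dioxin-4-one (triketo-dioxinone, racemic) | CC(C)=CCC(C(=O)CC1=CC(=O)OC(C)(C)O1)C(=O)C(=O)c1c(OC)c(Br)c(C)c(Cl)c1OCOC | intermediate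
24 | 5-(ArA-carbonyl)-7-hydroxy-2,2-dimethyl-6-(3-methylbut-2-en-1-yl)-4H-1,3-benzodioxin-4-one | CC(C)=CCc1c(O)cc2OC(C)(C)OC(=O)c2c1C(=O)c1c(OC)c(Br)c(C)c(Cl)c1OCOC | intermediate
25 | 5-(ArA-carbonyl)-7-(methoxymethoxy)-2,2-dimethyl-6-(3-methylbut-2-en-1-yl)-4H-1,3-benzodioxin-4-one | CC(C)=CCc1c(OCOC)cc2OC(C)(C)OC(=O)c2c1C(=O)c1c(OC)c(Br)c(C)c(Cl)c1OCOC | intermediate
26 | 2-(ArA-carbonyl)-6-hydroxy-4-(methoxymethoxy)-3-(3-methylbut-2-en-1-yl)benzaldehyde | CC(C)=CCc1c(OCOC)cc(O)c(C=O)c1C(=O)c1c(OC)c(Br)c(C)c(Cl)c1OCOC | intermediate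
27 | Pestalone H, 2-(3-bromo-5-chloro-6-hydroxy-2-methoxy-4-methylbenzoyl)-4,6-dihydroxy-3-(3-methylbut-2-en-1-yl)benzaldehyde (achiral) | COc1c(Br)c(C)c(Cl)c(O)c1C(=O)c1c(C=O)c(O)cc(O)c1CC=C(C)C | target

**Totals**
Total step count: 16. Longest linear sequence: 14 steps (steps 1–9, then 12–16); steps 10–11 form the second branch.

**Three steps most likely to fail, with fallbacks**

Step 12 (dianion aldol onto the arylglyoxal). The glyoxal may hydrate or oligomerise, and the aldolate may revert. The fallback replaces the aldol addition by an irreversible Claisen acylation at the final oxidation level. It sets out from 13: Pinnick oxidation (NaClO2, NaH2PO4, 2-methyl-2-butene, t-BuOH/H2O) gives 2-(ArA)-2-oxoacetic acid F1. Amide coupling (MeNHOMe·HCl, EDC·HCl, iPr2NEt, CH2Cl2) gives N-methoxy-N-methyl-2-(ArA)-2-oxoacetamide F2. Acylation of dianion 21 (2 equiv, THF, −78 °C) with F2 at the amide carbonyl, the aryl ketone being shielded, gives the triketo-dioxinone directly. The fallback comes back to the route at 23 and continues with Et3N to 24.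

Step 13 (oxidation and aromatisation through the 1,2,4-tricarbonyl array). Over-oxidation, retro-Claisen or benzilic-type cleavage of the α-diketone could compete with ring closure. The fallback carries the benzylic carbon through ring formation as a silyl-protected carbinol, so that the cyclisation is an ordinary diketo-dioxinone aromatisation. It sets out from 10: TBSOTf/2,6-lutidine gives tert-butyl{[1-(ArA)prop-2-en-1-yl]oxy}dimethylsilane F3. Ozonolysis (O3, then Me2S) passes through its secondary ozonide F4 to 2-(ArA)-2-[(tert-butyldimethylsilyl)oxy]acetaldehyde F5. Aldol addition of dianion 21 gives the β-hydroxy ketone 6-{3-[2-(ArA)-2-(tert-butyldimethylsilyloxy)-1-hydroxyethyl]-6-methyl-2-oxohept-5-en-1-yl}-2,2-dimethyl-4H-1,3-dioxin-4-one F6. DMP gives the crude diketo-dioxinone 6-{3-[2-(ArA)-2-(tert-butyldimethylsilyloxy)acetyl]-6-methyl-2-oxohept-5-en-1-yl}-2,2-dimethyl-4H-1,3-dioxin-4-one F7, which Et3N aromatises to 5-[(ArA)(tert-butyldimethylsilyloxy)methyl]-7-hydroxy-2,2-dimethyl-6-(3-methylbut-2-en-1-yl)-4H-1,3-benzodioxin-4-one F8. MOMCl/iPr2NEt gives its 7-methoxymethyl ether F9. HF·pyridine in THF (non-basic, to prevent translactonisation of the freed carbinol onto the acetonide lactone) gives 5-[(ArA)(hydroxy)methyl]-7-(methoxymethoxy)-2,2-dimethyl-6-(3-methylbut-2-en-1-yl)-4H-1,3-benzodioxin-4-one F10. Immediate DMP oxidation of the diaryl carbinol brings the fallback back to the route at 25.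

Step 15 (partial DIBAL-H reduction next to the diaryl ketone). Over-reduction to the benzylic alcohol or an inseparable aldehyde/alcohol mixture is possible. The fallback abandons the partial reduction for a reduce-then-reoxidise sequence. It sets out from 25: LiBH4 (THF, 0 °C) reduces the lactone completely, leaving the hindered ketone, to (ArA)[3-hydroxy-2-(hydroxymethyl)-5-(methoxymethoxy)-6-(3-methylbut-2-en-1-yl)phenyl]methanone F11. Activated MnO2 (CH2Cl2, rt) then oxidises only the primary benzylic alcohol to the aldehyde, and the fallback comes back to the route at 26.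

**Further compounds**
F1 | step 12 | 2-(ArA)-2-oxoacetic acid | OC(=O)C(=O)c1c(OC)c(Br)c(C)c(Cl)c1OCOC
F2 | step 12 | N-methoxy-N-methyl-2-(ArA)-2-oxoacetamide | CON(C)C(=O)C(=O)c1c(OC)c(Br)c(C)c(Cl)c1OCOC
F3 | step 13 | tert-butyl{[1-(ArA)prop-2-en-1-yl]oxy}dimethylsilane (racemic) | C=CC(O[Si](C)(C)C(C)(C)C)c1c(OC)c(Br)c(C)c(Cl)c1OCOC
F4 | step 13 | 3-[(ArA)(tert-butyldimethylsilyloxy)methyl]-1,2,4-trioxolane (secondary ozonide of F3) | CC(C)(C)[Si](C)(C)OC(C1OCOO1)c1c(OC)c(Br)c(C)c(Cl)c1OCOC
F5 | step 13 | 2-(ArA)-2-[(tert-butyldimethylsilyl)oxy]acetaldehyde (racemic) | O=CC(O[Si](C)(C)C(C)(C)C)c1c(OC)c(Br)c(C)c(Cl)c1OCOC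
F6 | step 13 | 6-{3-[2-(ArA)-2-(tert-butyldimethylsilyloxy)-1-hydroxyethyl]-6-methyl-2-oxohept-5-en-1-yl}-2,2-dimethyl-4H-1,3-dioxin-4-one (diastereomer mixture) | CC(C)=CCC(C(=O)CC1=CC(=O)OC(C)(C)O1)C(O)C(O[Si](C)(C)C(C)(C)C)c1c(OC)c(Br)c(C)c(Cl)c1OCOC
F7 | step 13 | 6-{3-[2-(ArA)-2-(tert-butyldimethylsilyloxy)acetyl]-6-methyl-2-oxohept-5-en-1-yl}-2,2-dimethyl-4H-1,3-dioxin-4-one (diastereomer mixture) | CC(C)=CCC(C(=O)CC1=CC(=O)OC(C)(C)O1)C(=O)C(O[Si](C)(C)C(C)(C)C)c1c(OC)c(Br)c(C)c(Cl)c1OCOC
F8 | step 13 | 5-[(ArA)(tert-butyldimethylsilyloxy)methyl]-7-hydroxy-2,2-dimethyl-6-(3-methylbut-2-en-1-yl)-4H-1,3-benzodioxin-4-one (racemic) | CC(C)=CCc1c(O)cc2OC(C)(C)OC(=O)c2c1C(O[Si](C)(C)C(C)(C)C)c1c(OC)c(Br)c(C)c(Cl)c1OCOC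
F9 | step 13 | 5-[(ArA)(tert-butyldimethylsilyloxy)methyl]-7-(methoxymethoxy)-2,2-dimethyl-6-(3-methylbut-2-en-1-yl)-4H-1,3-benzodioxin-4-one (racemic) | CC(C)=CCc1c(OCOC)cc2OC(C)(C)OC(=O)c2c1C(O[Si](C)(C)C(C)(C)C)c1c(OC)c(Br)c(C)c(Cl)c1OCOC
F10 | step 13 | 5-[(ArA)(hydroxy)methyl]-7-(methoxymethoxy)-2,2-dimethyl-6-(3-methylbut-2-en-1-yl)-4H-1,3-benzodioxin-4-one (racemic) | CC(C)=CCc1c(OCOC)cc2OC(C)(C)OC(=O)c2c1C(O)c1c(OC)c(Br)c(C)c(Cl)c1OCOC
F11 | step 15 | (ArA)[3-hydroxy-2-(hydroxymethyl)-5-(methoxymethoxy)-6-(3-methylbut-2-en-1-yl)phenyl]methanone | CC(C)=CCc1c(OCOC)cc(O)c(CO)c1C(=O)c1c(OC)c(Br)c(C)c(Cl)c1OCOC
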